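Both prenyl C–C bonds are traced back to aryl–O–C bonds. In ring A the prenylated C2 lies ortho to the C3 hydroxyl. In ring B the prenylated C3' lies ortho to the C4' hydroxyl and has a symmetry twin in C5' as long as O2' and O6' both stay unsubstituted. Heating the unprotected O3,O4'-bis(1,1-dimethylallyl) ether of (3-hydroxyphenyl)(2,4,6-trihydroxyphenyl)methanone should therefore move both tertiary allyl groups from oxygen to carbon with allylic inversion. This twofold aromatic Claisen rearrangement gives the target in one operation, with no deprotection. The ether is assembled in three steps from phloroglucinol, 3-hydroxybenzoic acid and 3-chloro-3-methylbut-1-yne.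

Key step: step 4

Locants: ring A is the 3-oxygenated ring (C1 bears the carbonyl). Ring B is the phloroglucinol-derived ring (primed locants, C1' bears the carbonyl). No compound in the route has a stereocentre or a stereogenic alkene.

Remark on the chemistry: only one of O2'–H and O6'–H can be hydrogen-bonded to the carbonyl at a time. The site selectivity of step 2 is therefore taken to rest on acidity (O4'), accessibility (O3, O4') and a limiting amount of the tertiary electrophile, not on chelation alone.

Step 1
Reactants: 1 phloroglucinol; 2 3-hydroxybenzoic acid
Product: 3 (3-hydroxyphenyl)(2,4,6-trihydroxyphenyl)methanone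
Conditions: P2O5/MeSO3H (7.7 wt% P2O5), 1 (1.3 equiv), 70 °C, 1 h; then ice-water, EtOAc extraction
Reagents that add atoms: none
Why: Dehydrative Friedel–Crafts acylation: the P2O5/MeSO3H medium activates the carboxylic acid towards the very nucleophilic phloroglucinol, whose three CH positions are equivalent, the first ketone deactivates ring B against a second acylation, any O-aroyl ester can return to the C-acyl product by Fries-type transfer in the acid, and xanthone closure is impossible because ring A has no oxygen ortho to the carbonyl.

Step 2
Reactants: 3 (3-hydroxyphenyl)(2,4,6-trihydroxyphenyl)methanone; 4 3-chloro-3-methylbut-1-yne (2.2 equiv)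
Product: 5 [2,6-dihydroxy-4-(2-methylbut-3-yn-2-yloxy)phenyl][3-(2-methylbut-3-yn-2-yloxy)phenyl]methanone
Conditions: 4 (2.2 equiv, in portions), CuI (5 mol%), DBU (3 equiv), MeCN, 0 °C to rt; kept below 40 °C on work-up
Reagents that add atoms: 3-chloro-3-methylbut-1-yne (compound 4, two equivalents), C#CC(C)(C)Cl
Why: Copper-catalysed propargylic O-alkylation of phenoxides with a tertiary propargylic chloride: O4' belongs to the most acidic hydroxyl (para to the carbonyl) and O3 is an unhindered ordinary phenoxide, whereas O2' and O6' are wedged against the aroyl group, take turns in the hydrogen bond to the carbonyl and are poor partners for a tertiary electrophile, so a limiting amount of 4 should stop the reaction at the bis-ether 5.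

Step 3
Reactants: 5 [2,6-dihydroxy-4-(2-methylbut-3-yn-2-yloxy)phenyl][3-(2-methylbut-3-yn-2-yloxy)phenyl]methanone
Product: 6 [2,6-dihydroxy-4-(2-methylbut-3-en-2-yloxy)phenyl][3-(2-methylbut-3-en-2-yloxy)phenyl]methanone
Conditions: H2 (1 atm), 5% Pd/CaCO3 poisoned with Pb(OAc)2, quinoline, EtOAc, rt, stopped after 2 equiv H2; filtered, concentrated below 30 °C and used at once
Reagents that add atoms: none
Why: Lindlar semihydrogenation: terminal alkynes are adsorbed on the lead- and quinoline-poisoned palladium much more strongly than the vinyl groups they give, so hydrogen uptake can be stopped at two equivalents, the ketone, the phenols and the tertiary C–O bonds are not touched, no alkene geometry arises because both new alkenes are terminal, and keeping 6 cold avoids a premature rearrangement.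

Step 4
Reactants: 6 [2,6-dihydroxy-4-(2-methylbut-3-en-2-yloxy)phenyl][3-(2-methylbut-3-en-2-yloxy)phenyl]methanone
Product: 8 cudraphenone D, via ring-B-rearranged monoether 7 (not isolated)
Conditions: PhNEt2 (degassed), 130 °C, Ar, followed until 6 and 7 are consumed; EtOAc, cold 1 M HCl wash; SiO2 chromatography
Reagents that add atoms: none
Why: Each O–C(CH3)2–CH=CH2 unit and the adjacent aromatic C=C bond form a six-atom array that reorganises in a concerted suprafacial [3,3] shift of chair-like geometry, the vinyl CH2 terminus attacking the ortho carbon as the tertiary C–O bond breaks, and enolisation of the cyclohexadienone then regenerates the arene, so the allylic transposition turns each branched ether into a linear prenyl group (C2–CH2 on ring A, C3'–CH2 on ring B). The reaction type is the aromatic ortho-Claisen rearrangement of aryl 1,1-dimethylallyl ethers to ortho-prenylphenols, familiar from coumarins, xanthones and acylphenols and here run at two independent sites of one molecule; the ring B ether, which has the better aryloxide leaving group and the more electron-rich terminus, is expected to move first and give 7. No ring is closed and no stereocentre or stereogenic alkene is created, so neither a closure mode nor stereocontrol is at issue. Ring B needs no site control because C3' and C5' are symmetry-equivalent in 6, while ring A needs C2 over C4, which rests on the established tendency of a meta electron-withdrawing substituent (here the C1 aroyl carbonyl) to steer the shift to the ortho carbon it flanks; the bulk of the twisted aroyl group pulls the other way, so the C4 isomer is anticipated as a by-product to be removed by chromatography. Because the breaking bond is tertiary and allylic, the barrier lies well below that of a plain allyl ether, and about 130 °C should suffice, a temperature that the free phenols, the diaryl ketone and the new trisubstituted alkenes tolerate. The weakly basic solvent buffers the acidic ring B phenols and should thereby suppress ionisation of the tertiary ethers (loss of isoprene) and acid-promoted chroman closure of a prenyl group onto a neighbouring hydroxyl.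

Compound list
1 | phloroglucinol (benzene-1,3,5-triol) | Oc1cc(O)cc(O)c1 | starting material
2 | 3-hydroxybenzoic acid | O=C(O)c1cccc(O)c1 | starting material
3 | (3-hydroxyphenyl)(2,4,6-trihydroxyphenyl)methanone | O=C(c1cccc(O)c1)c1c(O)cc(O)cc1O | intermediate
4 | 3-chloro-3-methylbut-1-yne | C#CC(C)(C)Cl | starting material
5 | [2,6-dihydroxy-4-(2-methylbut-3-yn-2-yloxy)phenyl][3-(2-methylbut-3-yn-2-yloxy)phenyl]methanone (O3,O4'-bis(1,1-dimethylpropargyl) ether of 3) | C#CC(C)(C)Oc1cccc(C(=O)c2c(O)cc(OC(C)(C)C#C)cc2O)c1 | intermediate
6 | [2,6-dihydroxy-4-(2-methylbut-3-en-2-yloxy)phenyl][3-(2-methylbut-3-en-2-yloxy)phenyl]methanone (O3,O4'-bis(1,1-dimethylallyl) ether of 3) | C=CC(C)(C)Oc1cccc(C(=O)c2c(O)cc(OC(C)(C)C=C)cc2O)c1 | intermediate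
7 | [3-(2-methylbut-3-en-2-yloxy)phenyl][2,4,6-trihydroxy-3-(3-methylbut-2-enyl)phenyl]methanone (ring-B-rearranged monoether, not isolated) | C=CC(C)(C)Oc1cccc(C(=O)c2c(O)cc(O)c(CC=C(C)C)c2O)c1 | intermediate
8 | cudraphenone D ([3-hydroxy-2-(3-methylbut-2-enyl)phenyl][2,4,6-trihydroxy-3-(3-methylbut-2-enyl)phenyl]methanone) | CC(C)=CCc1c(O)cccc1C(=O)c1c(O)cc(O)c(CC=C(C)C)c1O | target

Total step count: 4
Longest linear sequence: 4 steps (1 or 2 to 3, 5, 6 and 8)

Steps most likely to fail

1. Step 4.
- **What may go wrong:** insufficient site selectivity on ring A, with migration to C4 competing with migration to the more crowded C2. The tertiary ethers may also ionise thermally and lose isoprene.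
- **Fallback (sets out from 1, returns at 8):** C4 is closed with a removable bromine, so the substrate enforces the site of migration. Phloroglucinol 1 is acylated with commercial 4-bromo-3-hydroxybenzoic acid (O=C(O)c1ccc(Br)c(O)c1) in P2O5/MeSO3H to give (4-bromo-3-hydroxyphenyl)(2,4,6-trihydroxyphenyl)methanone F1. Etherification with 4 (CuI, DBU, MeCN) gives the bromo bis(1,1-dimethylpropargyl) ether F2. Semihydrogenation over Pd/CaCO3 poisoned with Pb(OAc)2, which leaves aryl bromides intact, gives the bromo bis(1,1-dimethylallyl) ether F3. On heating in PhNEt2 the ring A group can settle only at C2, because a dienone formed at the brominated C4 cannot enolise and reverts, and this gives 4-bromocudraphenone D F4. Hydrodebromination with Pd(PPh3)4 and HCO2Na in DMF at 90 °C, a formate transfer reduction that spares trisubstituted alkenes and the ketone, then leads to 8.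

2. Step 2.
- **What may go wrong:** erosion of site selectivity among the four hydroxyls (a third etherification at O2' or O6'), C-alkylation of the electron-rich ring B, or base-induced elimination of the tertiary chloride before it is captured.
- **Fallback (sets out from 3, returns at 6, so step 3 is bypassed as well):** a Tsuji–Trost-type decarboxylative allylic etherification replaces the alkylation. 2-Methylbut-3-en-2-ol is converted with n-BuLi and Boc2O into tert-butyl 2-methylbut-3-en-2-yl carbonate F5. Compound 3 is then treated with F5 (about two equivalents) and Pd(PPh3)4 in THF at 0 to 5 °C. Zerovalent palladium ionises the carbonate, and the tert-butoxide released is the only base, so no more phenoxide forms than there is electrophile. At low temperature the phenoxide attacks the more substituted terminus of the prenyl-palladium complex and gives the branched ether under kinetic control. Hydroxyls held next to an aryl ketone are known to stay out of this reaction.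

3. Step 1.
- **What may go wrong:** O-acylation and self-condensation of the unprotected hydroxy acid, or a second acylation of ring B, giving polar mixtures that are hard to purify.
- **Fallback (sets out from 1, returns at 3):** a Houben–Hoesch reaction replaces the acylium chemistry. Compound 1 and commercial 3-hydroxybenzonitrile (N#Cc1cccc(O)c1) are treated with ZnCl2 and dry HCl in Et2O at 0 °C. The (3-hydroxyphenyl)(2,4,6-trihydroxyphenyl)methaniminium chloride F6 precipitates, which protects it from further reaction, and boiling water hydrolyses it to 3.

Further compounds
F1 | step 4 | (4-bromo-3-hydroxyphenyl)(2,4,6-trihydroxyphenyl)methanone | O=C(c1ccc(Br)c(O)c1)c1c(O)cc(O)cc1O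
F2 | step 4 | [4-bromo-3-(2-methylbut-3-yn-2-yloxy)phenyl][2,6-dihydroxy-4-(2-methylbut-3-yn-2-yloxy)phenyl]methanone (bromo bis(1,1-dimethylpropargyl) ether) | C#CC(C)(C)Oc1cc(C(=O)c2c(O)cc(OC(C)(C)C#C)cc2O)ccc1Br
F3 | step 4 | [4-bromo-3-(2-methylbut-3-en-2-yloxy)phenyl][2,6-dihydroxy-4-(2-methylbut-3-en-2-yloxy)phenyl]methanone (bromo bis(1,1-dimethylallyl) ether) | C=CC(C)(C)Oc1cc(C(=O)c2c(O)cc(OC(C)(C)C=C)cc2O)ccc1Br
F4 | step 4 | [4-bromo-3-hydroxy-2-(3-methylbut-2-enyl)phenyl][2,4,6-trihydroxy-3-(3-methylbut-2-enyl)phenyl]methanone (4-bromocudraphenone D) | CC(C)=CCc1c(O)c(Br)ccc1C(=O)c1c(O)cc(O)c(CC=C(C)C)c1O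
F5 | step 2 | tert-butyl 2-methylbut-3-en-2-yl carbonate | C=CC(C)(C)OC(=O)OC(C)(C)C
F6 | step 1 | (3-hydroxyphenyl)(2,4,6-trihydroxyphenyl)methaniminium chloride | [Cl-].[NH2+]=C(c1cccc(O)c1)c1c(O)cc(O)cc1O
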